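**Retrosynthetic overview**
1. The target is reached from a trans-decalin C1 ketone by acylation of O8, axial hydride reduction at C1 and removal of the protecting groups.
2. Key disconnection: C3–C4 and C5–C10 are formed together from one acyclic chain by an acetal-initiated ionic intramolecular [4+2] cycloaddition, which closes rings A and B at once and sets C4, C5 and C10.
3. Enabling feature: in ring A the C1 oxygen sits next to quaternary C10 and the C15 aldehyde sits on C4 next to ring-fusion carbon C5. This 1,4-relationship is the retron of a 2-silyloxydiene (C10=C1–C2=C3) plus an enal equivalent (C4=C5–C15). The C6/C7/C8 substituents of ring B are all equatorial and steer the fold of the tether.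
4. The acyclic precursor comes from an Evans syn-aldol of an itaconate imide with fumaraldehyde mono-acetal (C6, C7), a Fukuyama ketone synthesis (C8–C9), a reagent-controlled ketone reduction (C8) and a vinyl addition to a lactone (C1–C2).
5. Ring order: a temporary γ-lactone tying O8 to C1 (closed in step 7, opened in step 8), then rings A and B simultaneously (step 10).

Key step: step 10

Numbering: C1–C15 are the skeletal atoms of the target (C1 carbinol next to quaternary C10, C4 bearing aldehyde C15, C5 ring-fusion CH, C6 OH, C7 bearing C11(=C13)–C12 acid, C8 acyloxy, C14 angular methyl). The C7 descriptor switches between R and S along the route by priority change only.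
Assumption: the zinc reagent is used as its commercial (R)-enantiomer so that intermediates are single isomers; its stereocenter (C10) is erased in step 9, so either enantiomer or the racemate would serve.

**Step 1**
Reactants: 1 (S)-4-benzyloxazolidin-2-one; 2 itaconic anhydride
Product: 3 4-[(S)-4-benzyl-2-oxooxazolidin-3-yl]-2-methylene-4-oxobutanoic acid
Conditions: n-BuLi, THF, -78 °C; then 2, -78 °C; 1 M HCl
Reagents that add atoms: none
Why: N-acylation of the lithiated oxazolidinone by ring opening of the cyclic anhydride at its non-conjugated carbonyl (next to CH2), which leaves the conjugated acrylic acid free; no stereocenter is formed.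

**Step 2**
Reactants: 3
Product: 4 tert-butyl 4-[(S)-4-benzyl-2-oxooxazolidin-3-yl]-2-methylene-4-oxobutanoate
Conditions: Cl3CC(=NH)OtBu, BF3·OEt2 (cat.), CH2Cl2/cyclohexane, rt
Reagents that add atoms: tert-butyl 2,2,2-trichloroacetimidate, CC(C)(C)OC(=N)C(Cl)(Cl)Cl
Why: Acid-catalysed tert-butylation of the carboxylic acid by the trichloroacetimidate, chosen because no base is present that could move the exocyclic double bond into conjugation; no stereocenter is formed.

**Step 3**
Reactants: 4; 5 (E)-4,4-dimethoxybut-2-enal (fumaraldehyde mono(dimethyl acetal))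
Product: 6 tert-butyl (3S,4R,5E)-3-[(S)-4-benzyl-2-oxooxazolidine-3-carbonyl]-4-hydroxy-7,7-dimethoxy-2-methylenehept-5-enoate
Conditions: Bu2BOTf, i-Pr2NEt, CH2Cl2, -78 to 0 °C; then 5, -78 to 0 °C; pH 7 buffer, MeOH, H2O2, 0 °C
Reagents that add atoms: none
Why: Evans syn-aldol reaction: the Z boron enolate reacts at its α-carbon (C7) with the aldehyde carbon (C6) through a closed chair transition state, the (S)-benzyl group shields one enolate face, and C6 and C7 are set as in the target (C6–OH and the C7 acrylate syn); the enal reacts 1,2 and the acetal is untouched.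

**Step 4**
Reactants: 6
Product: 7 tert-butyl (3S,4R,5E)-3-[(S)-4-benzyl-2-oxooxazolidine-3-carbonyl]-4-(tert-butyldimethylsilyloxy)-7,7-dimethoxy-2-methylenehept-5-enoate
Conditions: TBSOTf, 2,6-lutidine, CH2Cl2, -78 °C
Reagents that add atoms: tert-butyldimethylsilyl triflate, CC(C)(C)[Si](C)(C)OS(=O)(=O)C(F)(F)F
Why: Silyl ether formation at the only free hydroxyl (O6), which removes the one proton donor before the thiolate step and keeps O6 distinct from O8 for the rest of the route; no stereocenter changes.

**Step 5**
Reactants: 7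
Product: 8 tert-butyl (3S,4R,5E)-4-(tert-butyldimethylsilyloxy)-3-(ethylsulfanylcarbonyl)-7,7-dimethoxy-2-methylenehept-5-enoate
Conditions: LiSEt (from EtSH and n-BuLi, no excess thiol), THF, -20 °C; aq. NH4Cl
Reagents that add atoms: ethanethiol (as its lithium salt), CCS
Why: Thiolysis of the imide (nucleophilic acyl substitution at the exocyclic carbonyl, auxiliary 1 released for reuse) gives the thioester; without a proton donor a thia-Michael adduct of the hindered tert-butyl acrylate cannot be protonated and reverts, and C6 and C7 are untouched.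

**Step 6**
Reactants: 8; 9 (R)-(3-methoxy-2-methyl-3-oxopropyl)zinc bromide
Product: 10 1-tert-butyl 7-methyl (3S,6S)-3-[(1R,2E)-1-(tert-butyldimethylsilyloxy)-4,4-dimethoxybut-2-enyl]-6-methyl-2-methylene-4-oxoheptanedioate
Conditions: PdCl2(PPh3)2 (5 mol%), THF/PhMe, rt; aq. NH4Cl
Reagents that add atoms: none
Why: Fukuyama coupling: zerovalent palladium inserts into the acyl C–S bond and the acylpalladium thiolate is alkylated by the ester-bearing alkylzinc bromide, which forms C8–C9 and stops at the ketone; C10 comes from the reagent and its configuration is of no consequence.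

**Step 7**
Reactants: 10
Product: 12 tert-butyl (3R,4R,5E)-4-(tert-butyldimethylsilyloxy)-7,7-dimethoxy-3-[(2S,4S)-4-methyl-5-oxotetrahydrofuran-2-yl]-2-methylenehept-5-enoate, via C8 hydroxy methyl ester 11 (not isolated)
Conditions: (R)-1-methyl-3,3-diphenyltetrahydro-1H,3H-pyrrolo[1,2-c][1,3,2]oxazaborole (0.5 equiv), catecholborane, PhMe, -78 °C; MeOH; then pyridinium p-toluenesulfonate (cat.), PhMe, 40 °C
Reagents that add atoms: none
Why: Corey-Bakshi-Shibata reduction: the oxazaborolidine binds the ketone oxygen anti to the branched C7 side and delivers hydride under reagent control, setting C8 with O8 syn to O6 and to the C7 acrylate as in the target; the γ-hydroxy methyl ester then lactonizes, tying O8 to C1 in a temporary five-membered ring.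

**Step 8**
Reactants: 12
Product: 13 tert-butyl (3R,4R,5E)-4-(tert-butyldimethylsilyloxy)-3-[(1S,3S)-1-hydroxy-3-methyl-4-oxohex-5-enyl]-7,7-dimethoxy-2-methylenehept-5-enoate
Conditions: CH2=CHMgBr (1.1 equiv), THF, -78 °C; aq. NH4Cl at -78 °C
Reagents that add atoms: vinylmagnesium bromide, C=C[Mg]Br
Why: Mono-addition of a vinyl Grignard reagent to a γ-lactone: the magnesium lactolate survives at -78 °C and opens only on quench, so the lactone carbonyl (C1) becomes the vinyl ketone and O8–H is released; no stereocenter changes.

**Step 9**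
Reactants: 13
Product: 14 tert-butyl (3R,4R,5E)-4-(tert-butyldimethylsilyloxy)-7,7-dimethoxy-2-methylene-3-[(1S,3Z)-3-methyl-1,4-bis(triethylsilyloxy)hexa-3,5-dienyl]hept-5-enoate (Z isomer written; expected beside its 3E isomer and used as the mixture)
Conditions: Et3SiOTf (2.4 equiv), Et3N (3.5 equiv), CH2Cl2, -78 to -20 °C; non-aqueous work-up, used at once
Reagents that add atoms: triethylsilyl triflate, CC[Si](CC)(CC)OS(=O)(=O)C(F)(F)F
Why: Soft enolization (silyl triflate/amine): O8–H is silylated and the ketone gives the cross-conjugated 2-silyloxydiene by loss of its only α-proton (C10–H; the vinyl side has none), which erases the C10 stereocenter; the isomer with methyl cis to vinyl should be slightly favoured.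

**Step 10**
Reactants: 14
Product: 16 trans-decalin ketone (C1 ketone; 4α-CH(OMe)2; 5α-H; 6α-OTBS; 7β-C(=CH2)CO2tBu; 8α-OH; 10β-CH3), via decalin silyl enol ether 15 (not isolated)
Conditions: Me3SiOTf (0.1 equiv), 2,6-di-tert-butyl-4-methylpyridine (0.2 equiv), CH2Cl2 (0.005 M), -78 to -40 °C; then MeOH, pyridinium p-toluenesulfonate, 0 °C to rt
Reagents that add atoms: none
Why: Proposed new method: Me3SiOTf ionizes the allylic dimethyl acetal to a 1-methoxyallyl cation (Me3SiOMe held in reserve), enol ether carbon C10 adds to C5, the new C4=C15 methyl enol ether closes onto C3 of the silyloxyallyl cation and Me3SiOMe returns methoxide to C15, so the net change is an ionic intramolecular [4+2] cycloaddition that keeps C15 protected; the closest known reaction types are the acid-catalysed ionic Diels-Alder reaction of α,β-unsaturated acetals, the Lewis acid promoted intramolecular Diels-Alder reaction of 2-silyloxy-1,7,9-decatrienes and the silyl triflate mediated intramolecular double Michael (Mukaiyama-Michael) reaction. Ring B closes by 6-exo-trig attack of C10 on C5 (attack at C15 would need an eight-membered ring) and ring A by 6-endo-trig attack of C4 on C3, or both in one asynchronous endo transition state. C5 and C10 are controlled by a chair-like ring B transition state in which the C6 silyloxy, C7 acrylate and C8 silyloxy groups are all equatorial, the large C1 unit is equatorial and the methyl group axial, giving the trans ring fusion (H5 α, methyl β); C4 is controlled by the preference of the C15 acetal carbon for the equatorial (endo) position away from the axial methyl group. The selectivities needed are 1,4- over 1,2-attack on the cation, secured by ring size, and π-facial selectivity, secured by the C6–C8 stereotriad of the tether. The step is stereoconvergent: the C10 configuration of 13 is already erased in 14, and because C10–C1 becomes a freely rotating single bond once C5–C10 is formed, both enol ether isomers of 14 should funnel into 15. Methanolysis with pyridinium p-toluenesulfonate then cleaves the silyl enol ether and the O8 triethylsilyl ether but leaves the dimethyl acetal, the TBS ether and the tert-butyl ester.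

**Step 11**
Reactants: 17 ethyl 2-(hydroxymethyl)acrylate
Product: 18 ethyl 2-[(tert-butyldimethylsilyloxy)methyl]acrylate
Conditions: TBSCl, imidazole, CH2Cl2, 0 °C to rt
Reagents that add atoms: tert-butyldimethylsilyl chloride, CC(C)(C)[Si](C)(C)Cl
Why: Silyl ether protection of the primary allylic alcohol (silylation through the N-silylimidazolium); no stereocenter.

**Step 12**
Reactants: 18
Product: 19 2-[(tert-butyldimethylsilyloxy)methyl]acrylic acid
Conditions: LiOH, THF/H2O, 0 °C; 1 M HCl to pH 4 at 0 °C
Reagents that add atoms: lithium hydroxide, [Li+].[OH-]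
Why: Saponification of the ethyl ester (acyl substitution is faster than conjugate addition of hydroxide to the 2-substituted acrylate), with careful acidification so that the silyl ether survives.

**Step 13**
Reactants: 16; 19
Product: 20 O8 ester of 16 (8α-O-acyl = 2-[(tert-butyldimethylsilyloxy)methyl]acryloyl; C1 ketone; other groups as in 16)
Conditions: 1-ethyl-3-(3-dimethylaminopropyl)carbodiimide hydrochloride, 4-(dimethylamino)pyridine, CH2Cl2, 0 °C to rt
Reagents that add atoms: none
Why: Steglich esterification at O8–H, the only free hydroxyl of 16; the C8–O bond is not touched, so the configuration at C8 is retained.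

**Step 14**
Reactants: 20
Product: 21 1β-alcohol (C1 R; other groups as in 20)
Conditions: NaBH4, CeCl3·7H2O, MeOH, -78 to -40 °C; aq. NH4Cl
Reagents that add atoms: none
Why: Luche reduction: the small cerium-modified borohydride attacks the C1 ketone axially on the face anti to the axial C10 methyl group, giving the equatorial 1β-alcohol as in the target, while CeCl3 suppresses conjugate reduction of the two acrylates and the acetal shields C15.

**Step 15**
Reactants: 21
Product: 23 C12 carboxylic acid C15 aldehyde (1β-OH free; 6α-OTBS; side-chain CH2OTBS), via silylated lutidinium salt 22 (not isolated)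
Conditions: Me3SiOTf, 2,6-lutidine, CH2Cl2, 0 °C to rt; then H2O; aq. citric acid/THF
Reagents that add atoms: water, O
Why: Silyl triflate/pyridine-base deprotection: Me3SiOTf converts the tert-butyl ester into the silyl ester with loss of isobutene and the dimethyl acetal into an N-(α-methoxyalkyl)lutidinium salt that water hydrolyses to the aldehyde, all without protic acid, so the TBS ethers, both acrylates and the equatorial (thermodynamically favoured) C4 configuration are kept.

**Step 16**
Reactants: 23
Product: 24 target, CNP0599450.1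
Conditions: HF·pyridine, pyridine, THF, 0 °C to rt
Reagents that add atoms: none
Why: Fluoride-mediated desilylation with pyridine-buffered HF·pyridine removes both TBS ethers under conditions too mild for lactonization of the γ-hydroxy acid, acyl migration or epimerization at C4; no stereocenter changes.

**Compound list**
1 | (S)-4-benzyloxazolidin-2-one | O=C1OC[C@H](Cc2ccccc2)N1 | starting material
2 | itaconic anhydride | C=C1CC(=O)OC1=O | starting material
3 | 4-[(S)-4-benzyl-2-oxooxazolidin-3-yl]-2-methylene-4-oxobutanoic acid | O=C1OC[C@H](Cc2ccccc2)N1C(=O)CC(=C)C(=O)O | intermediate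
4 | tert-butyl 4-[(S)-4-benzyl-2-oxooxazolidin-3-yl]-2-methylene-4-oxobutanoate | O=C1OC[C@H](Cc2ccccc2)N1C(=O)CC(=C)C(=O)OC(C)(C)C | intermediate
5 | (E)-4,4-dimethoxybut-2-enal | O=C/C=C/C(OC)OC | starting material
6 | syn-aldol adduct (C6 R, C7 S) | O=C1OC[C@H](Cc2ccccc2)N1C(=O)[C@@H](C(=C)C(=O)OC(C)(C)C)[C@H](O)/C=C/C(OC)OC | intermediate
7 | O6-TBS ether of 6 | O=C1OC[C@H](Cc2ccccc2)N1C(=O)[C@@H](C(=C)C(=O)OC(C)(C)C)[C@H](O[Si](C)(C)C(C)(C)C)/C=C/C(OC)OC | intermediate
8 | S-ethyl thioester (C8) | CCSC(=O)[C@@H](C(=C)C(=O)OC(C)(C)C)[C@H](O[Si](C)(C)C(C)(C)C)/C=C/C(OC)OC | intermediate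
9 | (R)-(3-methoxy-2-methyl-3-oxopropyl)zinc bromide | COC(=O)[C@@H](C)C[Zn]Br | starting material
10 | C8 ketone with C1 methyl ester | COC(=O)[C@@H](C)CC(=O)[C@@H](C(=C)C(=O)OC(C)(C)C)[C@H](O[Si](C)(C)C(C)(C)C)/C=C/C(OC)OC | intermediate
11 | C8 hydroxy methyl ester (C8 S) | COC(=O)[C@@H](C)C[C@H](O)[C@@H](C(=C)C(=O)OC(C)(C)C)[C@H](O[Si](C)(C)C(C)(C)C)/C=C/C(OC)OC | intermediate
12 | γ-lactone (O8 to C1) | O=C1O[C@@H](C[C@@H]1C)[C@@H](C(=C)C(=O)OC(C)(C)C)[C@H](O[Si](C)(C)C(C)(C)C)/C=C/C(OC)OC | intermediate
13 | γ-hydroxy vinyl ketone | C=CC(=O)[C@@H](C)C[C@H](O)[C@@H](C(=C)C(=O)OC(C)(C)C)[C@H](O[Si](C)(C)C(C)(C)C)/C=C/C(OC)OC | intermediate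
14 | bis(triethylsilyl) silyloxytriene acetal (Z isomer written) | C=C/C(O[Si](CC)(CC)CC)=C(\C)C[C@H](O[Si](CC)(CC)CC)[C@@H](C(=C)C(=O)OC(C)(C)C)[C@H](O[Si](C)(C)C(C)(C)C)/C=C/C(OC)OC | intermediate
15 | trans-decalin silyl enol ether (C1(OSiEt3)=C2, 8α-OSiEt3) | COC(OC)[C@@H]1CC=C(O[Si](CC)(CC)CC)[C@]2(C)C[C@H](O[Si](CC)(CC)CC)[C@@H](C(=C)C(=O)OC(C)(C)C)[C@H](O[Si](C)(C)C(C)(C)C)[C@@H]12 | intermediate
16 | trans-decalin C1 ketone, 8α-OH | COC(OC)[C@@H]1CCC(=O)[C@]2(C)C[C@H](O)[C@@H](C(=C)C(=O)OC(C)(C)C)[C@H](O[Si](C)(C)C(C)(C)C)[C@@H]12 | intermediate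
17 | ethyl 2-(hydroxymethyl)acrylate | C=C(CO)C(=O)OCC | starting material
18 | ethyl 2-[(tert-butyldimethylsilyloxy)methyl]acrylate | C=C(CO[Si](C)(C)C(C)(C)C)C(=O)OCC | intermediate
19 | 2-[(tert-butyldimethylsilyloxy)methyl]acrylic acid | C=C(CO[Si](C)(C)C(C)(C)C)C(=O)O | intermediate
20 | O8 ester, C1 ketone | COC(OC)[C@@H]1CCC(=O)[C@]2(C)C[C@H](OC(=O)C(=C)CO[Si](C)(C)C(C)(C)C)[C@@H](C(=C)C(=O)OC(C)(C)C)[C@H](O[Si](C)(C)C(C)(C)C)[C@@H]12 | intermediate
21 | 1β-alcohol | COC(OC)[C@@H]1CC[C@@H](O)[C@]2(C)C[C@H](OC(=O)C(=C)CO[Si](C)(C)C(C)(C)C)[C@@H](C(=C)C(=O)OC(C)(C)C)[C@H](O[Si](C)(C)C(C)(C)C)[C@@H]12 | intermediate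
22 | trimethylsilyl ester, O1 trimethylsilyl ether, C15 N-(α-methoxyalkyl)-2,6-lutidinium triflate (both C15 epimers) | COC([n+]1c(C)cccc1C)[C@@H]1CC[C@@H](O[Si](C)(C)C)[C@]2(C)C[C@H](OC(=O)C(=C)CO[Si](C)(C)C(C)(C)C)[C@@H](C(=C)C(=O)O[Si](C)(C)C)[C@H](O[Si](C)(C)C(C)(C)C)[C@@H]12.[O-]S(=O)(=O)C(F)(F)F | intermediate
23 | C12 acid, C15 aldehyde, bis-TBS ether | O=C[C@@H]1CC[C@@H](O)[C@]2(C)C[C@H](OC(=O)C(=C)CO[Si](C)(C)C(C)(C)C)[C@@H](C(=C)C(=O)O)[C@H](O[Si](C)(C)C(C)(C)C)[C@@H]12 | intermediate
24 | CNP0599450.1 (1R,4R,5S,6R,7S,8S,10R) | C=C(CO)C(=O)O[C@H]1C[C@]2(C)[C@@H]([C@@H](O)[C@@H]1C(=C)C(=O)O)[C@H](C=O)CC[C@H]2O | target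

**Step count**
Total: 16 steps. Longest linear sequence: 14 steps (steps 1–10 and 13–16); steps 11–12 make the side-chain acid.

**Three steps most likely to fail**

Step 10 (proposed new method). What may go wrong: capture of the alkoxyallyl cation by a silyl ether oxygen or by a second molecule instead of by the enol ether carbon, or loss of ring-fusion selectivity if the first C–C bond forms through a boat-like fold. Fallback with known chemistry, from 14 back to 16: the dimethyl acetal of 14 would be cleaved under non-protic conditions that spare silyl enol ethers (Et3SiOTf, 2,4,6-collidine, CH2Cl2, 0 °C; then water) to give the trienal F1. F1 would undergo the established Lewis acid promoted intramolecular Diels-Alder reaction of a 2-silyloxy-1,7,9-decatrienal (Me2AlCl, CH2Cl2, -78 °C, or heat in toluene) to give the cycloadduct aldehyde F2 through the endo transition state. HC(OMe)3 and pyridinium p-toluenesulfonate in MeOH would then re-form the dimethyl acetal and remove both triethylsilyl groups, which returns the route to 16. In this concerted variant only the Z enol ether is productive, so the E isomer is lost.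

Step 3. What may go wrong: migration of the exocyclic double bond into conjugation with the imide under the amine base before the boron enolate has formed, or reaction of the dienolate at its γ-carbon (C13). Fallback, from 4 back to 6: conjugate addition of benzeneselenol (PhSeH, Et3N cat., CH2Cl2) would mask the acrylate of 4 as the β-phenylselanyl ester F3 (both C11 epimers). F3 is an ordinary 2-substituted succinyl imide, a well-precedented substrate for the Evans syn-aldol reaction, and with 5 under the conditions of step 3 it would give the aldol adduct F4. Oxidation (H2O2, pyridine, CH2Cl2, 0 °C) and selenoxide syn-elimination, for which C11–H is the only β-hydrogen, would restore the methylene group and return the route to 6.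

Step 5. What may go wrong: conjugate addition of thiolate to the acrylate if a proton source is present, base-induced migration of the C11=C13 double bond through the acidic C7–H, or attack at the endocyclic carbamate carbonyl of the hindered imide. Fallback, from 7 back to 10: the auxiliary would be removed with lithium hydroperoxide (LiOH, H2O2, THF/H2O, 0 °C), which attacks only the exocyclic carbonyl and is too weakly basic to move the double bond, to give the carboxylic acid F5. 1-Chloro-N,N,2-trimethylprop-1-en-1-amine (CH2Cl2, 0 °C) would convert F5 under neutral conditions into the acid chloride F6. Palladium-catalysed acylation of zinc reagent 9 (Negishi acylation, Pd(PPh3)4, THF, 0 °C) would then give ketone 10.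

**Further compounds**
F1 | step 10 | trienal: tert-butyl (3R,4R,5E)-4-(tert-butyldimethylsilyloxy)-2-methylene-3-[(1S,3Z)-3-methyl-1,4-bis(triethylsilyloxy)hexa-3,5-dienyl]-7-oxohept-5-enoate | C=C/C(O[Si](CC)(CC)CC)=C(\C)C[C@H](O[Si](CC)(CC)CC)[C@@H](C(=C)C(=O)OC(C)(C)C)[C@H](O[Si](C)(C)C(C)(C)C)/C=C/C=O
F2 | step 10 | cycloadduct aldehyde (15 with CHO in place of CH(OMe)2) | O=C[C@@H]1CC=C(O[Si](CC)(CC)CC)[C@]2(C)C[C@H](O[Si](CC)(CC)CC)[C@@H](C(=C)C(=O)OC(C)(C)C)[C@H](O[Si](C)(C)C(C)(C)C)[C@@H]12
F3 | step 3 | tert-butyl 4-[(S)-4-benzyl-2-oxooxazolidin-3-yl]-4-oxo-2-(phenylselanylmethyl)butanoate (both C11 epimers) | O=C1OC[C@H](Cc2ccccc2)N1C(=O)CC(C[Se]c1ccccc1)C(=O)OC(C)(C)C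
F4 | step 3 | syn-aldol adduct of F3 with 5 (C6 and C7 as in 6; both C11 epimers) | O=C1OC[C@H](Cc2ccccc2)N1C(=O)[C@@H](C(C[Se]c1ccccc1)C(=O)OC(C)(C)C)[C@H](O)/C=C/C(OC)OC
F5 | step 5 | carboxylic acid (C8) from 7 | OC(=O)[C@@H](C(=C)C(=O)OC(C)(C)C)[C@H](O[Si](C)(C)C(C)(C)C)/C=C/C(OC)OC
F6 | step 5 | acid chloride of F5 | ClC(=O)[C@@H](C(=C)C(=O)OC(C)(C)C)[C@H](O[Si](C)(C)C(C)(C)C)/C=C/C(OC)OC
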